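The C1(cyclohexane)–C6(oxane) bond is formed by a lithiation–borylation 1,2-metalate shift in which ring carbon C1 migrates from boron to C6; the resulting C–B bond is oxidised to the C–O bond of the later oxane.
The feature that allows this: oxane C6 is a fully substituted carbon that carries ring oxygen O1 and is bonded directly to the cyclohexane methine C1, so C6–O1 can be read as an oxidised C–B bond and C6 as a lithiated secondary benzoate carbon.
Fragments: a C7 (S)-cyclohexenyl boronic ester (C1 set by sparteine-controlled lithiation–borylation, cyclohexene ring closed first by metathesis) and a C8 (S)-benzoate from 6-methylhept-5-en-2-one.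
The oxane ring is formed second, by 6-endo bromoetherification of the coupled dienol, which sets C3–Br from C6.
The cyclohexane halogens come last from the ring alkene: trans-diaxial chlorohydrin, then replacement of the tertiary hydroxyl by bromide with retention.

Key step: step 6

Remark: both enantiomers of sparteine and the named alcohol dehydrogenase are taken as purchasable. Locants used below: oxane O1, C2 (CMe2), C3 (CHBr), C6 (C bearing CH3 and the cyclohexyl group); cyclohexane C1 (CH bonded to C6), C3 (CHCl), C4 (CBr(CH3)).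

Step 1
Reactants: 1 4-methylpent-4-en-1-ol
Product: 2 4-methylpent-4-en-1-yl N,N-di(propan-2-yl)carbamate
Conditions: i-Pr2NC(O)Cl, Et3N, CH2Cl2, reflux
Reagents that add atoms: N,N-di(propan-2-yl)carbamoyl chloride, CC(C)N(C(C)C)C(Cl)=O
Why: Carbamoylation of the primary alcohol (acyl substitution) installs the carbamate that directs the α-lithiation and later serves as leaving group of the 1,2-shift in step 2; no stereocenter is formed.

Step 2
Reactants: 2 4-methylpent-4-en-1-yl N,N-di(propan-2-yl)carbamate; 3 4,4,5,5-tetramethyl-2-(prop-2-en-1-yl)-1,3,2-dioxaborolane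
Product: 6 4,4,5,5-tetramethyl-2-[(4S)-7-methylocta-1,7-dien-4-yl]-1,3,2-dioxaborolane, via lithiated carbamate 4 (not isolated), via boronate complex 5 (not isolated)
Conditions: s-BuLi, (+)-sparteine, Et2O, −78 °C; then 3, −78 °C; then reflux
Reagents that add atoms: none
Why: In this lithiation–borylation the (+)-sparteine/s-BuLi complex removes one enantiotopic α-proton to give the configurationally stable (R)-organolithium 4, borylation by 3 proceeds with retention to 5, and on warming the allyl group migrates from boron to carbon with inversion as the carbamate leaves, so the boron-bearing carbon (the later C1) should be set as (S) under reagent control.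

Step 3
Reactants: 6 4,4,5,5-tetramethyl-2-[(4S)-7-methylocta-1,7-dien-4-yl]-1,3,2-dioxaborolane
Product: 7 4,4,5,5-tetramethyl-2-[(1S)-4-methylcyclohex-3-en-1-yl]-1,3,2-dioxaborolane
Conditions: second-generation Grubbs catalyst RuCl2(=CHPh)(PCy3)(H2IMes) (5 mol%), CH2Cl2, 40 °C
Reagents that add atoms: none
Why: Ring-closing olefin metathesis between the monosubstituted and the 1,1-disubstituted alkene closes the six-membered ring as the trisubstituted cyclohexene with loss of ethene and leaves the C–B bond untouched, so the (S)-configuration of 6 becomes C1 of 7.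

Step 4
Reactants: 8 6-methylhept-5-en-2-one
Product: 9 (2R)-6-methylhept-5-en-2-ol
Conditions: alcohol dehydrogenase from Lactobacillus kefir, NADP+ (cat.), MgCl2 (1 mM), i-PrOH, aqueous phosphate buffer (pH 7), 30 °C
Reagents that add atoms: none
Why: Enzymatic asymmetric ketone reduction, with hydride delivered from the cofactor to the carbonyl face that this (R)-selective dehydrogenase prefers for methyl ketones and isopropanol as terminal reductant, should set C2 as (R).

Step 5
Reactants: 9 (2R)-6-methylhept-5-en-2-ol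
Product: 10 (2S)-6-methylhept-5-en-2-yl 2,4,6-tri(propan-2-yl)benzoate
Conditions: 2,4,6-(i-Pr)3C6H2CO2H, PPh3, DIAD, THF, 0 °C → rt
Reagents that add atoms: 2,4,6-tri(propan-2-yl)benzoic acid, CC(C)c1cc(C(C)C)c(C(O)=O)c(C(C)C)c1
Why: In the Mitsunobu reaction the hindered carboxylate displaces the alkoxyphosphonium ion by SN2, so the (R)-alcohol should give the (S)-benzoate with inversion, and the bulky aryl group later shields the ester carbonyl from s-BuLi.

Step 6
Reactants: 10 (2S)-6-methylhept-5-en-2-yl 2,4,6-tri(propan-2-yl)benzoate; 7 4,4,5,5-tetramethyl-2-[(1S)-4-methylcyclohex-3-en-1-yl]-1,3,2-dioxaborolane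
Product: 14 (2S)-6-methyl-2-[(1S)-4-methylcyclohex-3-en-1-yl]hept-5-en-2-ol, via lithiated benzoate 11 (not isolated), via boronate complex 12 (not isolated), via tertiary boronic ester 13 (not isolated)
Conditions: s-BuLi, TMEDA, cyclopentyl methyl ether, −60 °C; then 7, −60 °C → 50 °C; then NaOH, H2O2, THF/H2O, 0 °C → rt
Reagents that add atoms: hydrogen peroxide, OO
Why: s-BuLi/TMEDA removes the carbinol proton of 10 under direction of the benzoate carbonyl to give the configurationally stable tertiary α-oxy organolithium 11, which 7 borylates with retention to the boronate complex 12; on warming, the cyclohexenyl carbon C1 migrates from boron to C6 antiperiplanar to the departing benzoate (1,2-metalate rearrangement), and the C–B bond of 13 is then oxidised to C–OH with retention. The closest known reaction type is the lithiation–borylation of secondary dialkyl 2,4,6-triisopropylbenzoates with boronic esters to give tertiary boronic esters and tertiary alcohols. No ring is closed in this step. The new stereocenter C6 is controlled by the (S)-configuration of the benzoate carbon (retention on lithiation and borylation, inversion on migration, retention on oxidation, which maps (S)-10 onto (S)-C6 of 14), and C1 keeps the (S)-configuration of 7 because alkyl groups migrate from boron with retention. The step needs deprotonation only at the carbinol C–H and migration only of the ring carbon: the hindered aryl ester resists attack at the carbonyl and steers the base to the α-proton, and in 12 the cyclohexenyl group is the only carbon ligand on boron besides C6, the pinacol oxygens being non-migrating.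

Step 7
Reactants: 14 (2S)-6-methyl-2-[(1S)-4-methylcyclohex-3-en-1-yl]hept-5-en-2-ol
Product: 15 (3R,6S)-3-bromo-2,2,6-trimethyl-6-[(1S)-4-methylcyclohex-3-en-1-yl]oxane
Conditions: 2,4,4,6-tetrabromocyclohexa-2,5-dien-1-one (TBCO), MeNO2, 0 °C → rt, dark
Reagents that add atoms: 2,4,4,6-tetrabromocyclohexa-2,5-dien-1-one, O=C1C(Br)=CC(Br)(Br)C=C1Br
Why: Bromonium formation at the side-chain alkene and 6-endo capture by the C6 hydroxyl at the more substituted carbon (bromoetherification, anti addition) should close the oxane through a chair in which the cyclohexenyl group at C6 is equatorial, the smaller C6 methyl takes the axial site facing the axial C2 methyl and bromine is equatorial, which sets C3 as (R), trans to the cyclohexenyl group.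

Step 8
Reactants: 15 (3R,6S)-3-bromo-2,2,6-trimethyl-6-[(1S)-4-methylcyclohex-3-en-1-yl]oxane
Product: 16 (1R,2R,4S)-4-[(2S,5R)-5-bromo-2,6,6-trimethyloxan-2-yl]-2-chloro-1-methylcyclohexan-1-ol
Conditions: trichloroisocyanuric acid (0.34 equiv), acetone/H2O, 0 °C
Reagents that add atoms: trichloroisocyanuric acid, O=C1N(Cl)C(=O)N(Cl)C(=O)N1Cl; water, O
Why: Electrophilic chlorine adds to the ring alkene and water opens the chloronium ion at the tertiary carbon (chlorohydrin formation); with the oxanyl group equatorial, only the chloronium ion on the face trans to it can open trans-diaxially at that carbon, which should place chlorine at C3 trans and the hydroxyl at C4 cis to the oxanyl group.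

Step 9
Reactants: 16 (1R,2R,4S)-4-[(2S,5R)-5-bromo-2,6,6-trimethyloxan-2-yl]-2-chloro-1-methylcyclohexan-1-ol
Product: 17 (3R,6S)-3-bromo-6-[(1S,3R,4R)-4-bromo-3-chloro-4-methylcyclohexyl]-2,2,6-trimethyloxane
Conditions: Me3SiBr, CH2Cl2, −20 → 0 °C
Reagents that add atoms: bromotrimethylsilane, C[Si](C)(C)Br
Why: SN1 substitution of the tertiary alcohol with neighbouring-group participation, in which ionisation assisted by the antiperiplanar C–Cl bond gives a chloronium ion that bromide opens at the tertiary carbon from the face opposite to chlorine, should keep the trans-diaxial arrangement and so retain the C4 configuration.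

Compound list
1 | 4-methylpent-4-en-1-ol | CC(=C)CCCO | starting material
2 | 4-methylpent-4-en-1-yl N,N-di(propan-2-yl)carbamate | CC(=C)CCCOC(=O)N(C(C)C)C(C)C | intermediate
3 | 4,4,5,5-tetramethyl-2-(prop-2-en-1-yl)-1,3,2-dioxaborolane (allylboronic acid pinacol ester) | C=CCB1OC(C)(C)C(C)(C)O1 | starting material
4 | (1R)-1-lithio-4-methylpent-4-en-1-yl N,N-di(propan-2-yl)carbamate, bound to (+)-sparteine (lithiated carbamate) | [Li][C@H](CCC(C)=C)OC(=O)N(C(C)C)C(C)C | intermediate
5 | lithium boronate complex of 3 and 4: tetracoordinate boron bearing the allyl group, the pinacol oxygens and the (1R)-carbamate-bearing carbon | [Li+].C=CC[B-]1(OC(C)(C)C(C)(C)O1)[C@H](CCC(C)=C)OC(=O)N(C(C)C)C(C)C | intermediate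
6 | 4,4,5,5-tetramethyl-2-[(4S)-7-methylocta-1,7-dien-4-yl]-1,3,2-dioxaborolane | C=CC[C@H](CCC(C)=C)B1OC(C)(C)C(C)(C)O1 | intermediate
7 | 4,4,5,5-tetramethyl-2-[(1S)-4-methylcyclohex-3-en-1-yl]-1,3,2-dioxaborolane | CC1(C)OB(OC1(C)C)[C@H]2CCC(C)=CC2 | intermediate
8 | 6-methylhept-5-en-2-one | CC(=O)CCC=C(C)C | starting material
9 | (2R)-6-methylhept-5-en-2-ol | C[C@@H](O)CCC=C(C)C | intermediate
10 | (2S)-6-methylhept-5-en-2-yl 2,4,6-tri(propan-2-yl)benzoate | CC(C)c1cc(C(C)C)c(C(=O)O[C@@H](C)CCC=C(C)C)c(C(C)C)c1 | intermediate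
11 | (2S)-2-lithio-6-methylhept-5-en-2-yl 2,4,6-tri(propan-2-yl)benzoate (lithiated benzoate) | CC(C)c1cc(C(C)C)c(C(=O)O[C@@]([Li])(C)CCC=C(C)C)c(C(C)C)c1 | intermediate
12 | lithium boronate complex of 7 and 11: tetracoordinate boron bearing the pinacol oxygens, C1 of the (1S)-cyclohexenyl group and the (2S)-benzoate-bearing carbon | [Li+].CC(C)c1cc(C(C)C)c(C(=O)O[C@@](C)(CCC=C(C)C)[B-]2(OC(C)(C)C(C)(C)O2)[C@H]3CCC(C)=CC3)c(C(C)C)c1 | intermediate
13 | 4,4,5,5-tetramethyl-2-{(2R)-6-methyl-2-[(1S)-4-methylcyclohex-3-en-1-yl]hept-5-en-2-yl}-1,3,2-dioxaborolane | CC1(C)OB(OC1(C)C)[C@@](C)(CCC=C(C)C)[C@H]2CCC(C)=CC2 | intermediate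
14 | (2S)-6-methyl-2-[(1S)-4-methylcyclohex-3-en-1-yl]hept-5-en-2-ol | CC(C)=CCC[C@](C)(O)[C@H]1CCC(C)=CC1 | intermediate
15 | (3R,6S)-3-bromo-2,2,6-trimethyl-6-[(1S)-4-methylcyclohex-3-en-1-yl]oxane | CC1(C)O[C@](C)([C@H]2CCC(C)=CC2)CC[C@H]1Br | intermediate
16 | (1R,2R,4S)-4-[(2S,5R)-5-bromo-2,6,6-trimethyloxan-2-yl]-2-chloro-1-methylcyclohexan-1-ol | CC1(C)O[C@](C)([C@H]2CC[C@@](C)(O)[C@H](Cl)C2)CC[C@H]1Br | intermediate
17 | (3R,6S)-3-bromo-6-[(1S,3R,4R)-4-bromo-3-chloro-4-methylcyclohexyl]-2,2,6-trimethyloxane | CC1(C)O[C@](C)([C@H]2CC[C@@](C)(Br)[C@H](Cl)C2)CC[C@H]1Br | target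

Total step count: 9. Longest linear sequence: 7 steps (steps 1, 2, 3, 6, 7, 8, 9).

Steps most likely to fail

Step 6. Formation of the crowded boronate complex 12 from a tertiary organolithium and a secondary boronic ester may be slow or reversible, and 12 may lose the organolithium again faster than C1 migrates, returning 7. The fallback sets out from 7 and comes back to the route at 14. It introduces the two carbon substituents of C6 in the opposite order, so that the hindered ring boronate meets only a small carbenoid and the fully substituted centre is closed by migration of a primary group. Ethyl N,N-di(propan-2-yl)carbamate is lithiated with s-BuLi/(−)-sparteine (Et2O, −78 °C) and treated with 7; warming should give, by the same 1,2-shift (which forms the C1–C6 bond), the secondary boronic ester 4,4,5,5-tetramethyl-2-{(1R)-1-[(1S)-4-methylcyclohex-3-en-1-yl]ethyl}-1,3,2-dioxaborolane F1. Oxidation (NaOH, H2O2) gives (1R)-1-[(1S)-4-methylcyclohex-3-en-1-yl]ethan-1-ol F2, which is acylated with 2,4,6-tri(propan-2-yl)benzoyl chloride (NaH, THF, retention) to (1R)-1-[(1S)-4-methylcyclohex-3-en-1-yl]ethyl 2,4,6-tri(propan-2-yl)benzoate F3. Lithiation of F3 (s-BuLi, TMEDA, cyclopentyl methyl ether, −60 °C) is followed by borylation with 4,4,5,5-tetramethyl-2-(4-methylpent-3-en-1-yl)-1,3,2-dioxaborolane F4, prepared from 5-bromo-2-methylpent-2-ene through its Grignard reagent and 2-isopropoxy-4,4,5,5-tetramethyl-1,3,2-dioxaborolane. Migration of the primary alkyl group should give 13, and oxidation as in step 6 gives 14.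

Step 7. The bromonium ion may be opened at the less substituted carbon (5-exo closure to the oxolane isomer), the brominating agent may also attack the ring alkene, and the chair preference may be too weak to fix C3. The fallback sets out from 14 and comes back at 15; it brings bromine in as a nucleophile on a preformed oxane. Hg(OCOCF3)2 (MeNO2, 0 °C, then aqueous KBr) should cyclise 14 only at the more substituted alkene carbon to bromo[(3R,6S)-2,2,6-trimethyl-6-[(1S)-4-methylcyclohex-3-en-1-yl]oxan-3-yl]mercury F5. Oxidative demercuration (NaBH4, O2, DMF) gives the C3-epimeric (6S)-2,2,6-trimethyl-6-[(1S)-4-methylcyclohex-3-en-1-yl]oxan-3-ol F6, and Swern oxidation gives (6S)-2,2,6-trimethyl-6-[(1S)-4-methylcyclohex-3-en-1-yl]oxan-3-one F7. Reduction with LiBH(s-Bu)3 (THF, −78 °C) by equatorial attack should give the axial alcohol (3S,6S)-2,2,6-trimethyl-6-[(1S)-4-methylcyclohex-3-en-1-yl]oxan-3-ol F8. Sulfonylation (ClCH2SO2Cl, pyridine) gives (3S,6S)-2,2,6-trimethyl-6-[(1S)-4-methylcyclohex-3-en-1-yl]oxan-3-yl chloromethanesulfonate F9, and SN2 displacement with LiBr (DMF, 60 °C) with inversion gives 15.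

Step 9. The acid set free may open the di-tertiary oxane ether, the β-chloro cation may eliminate, and the halogens may scramble through the halonium ions. The fallback sets out from 16 and comes back at 17; it makes the tertiary C–Br bond by a neutral radical addition instead of ionisation. Anti elimination of water from 16 (SOCl2, pyridine, 0 °C) should give the two allylic chlorides (3R,6S)-3-bromo-6-[(1S,5R)-5-chloro-4-methylcyclohex-3-en-1-yl]-2,2,6-trimethyloxane F10 and (3R,6S)-3-bromo-6-[(1S,3R)-3-chloro-4-methylidenecyclohexyl]-2,2,6-trimethyloxane F11. The mixture is submitted to metal-hydride hydrogen atom transfer hydrobromination (Co(acac)2, t-BuOOH, Et3SiH, TsBr, n-PrOH, rt). Both alkenes give the same tertiary C4 radical, and bromine transfer anti to the axial C3–Cl bond should give 17.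

Further compounds
F1 | step 6 | 4,4,5,5-tetramethyl-2-{(1R)-1-[(1S)-4-methylcyclohex-3-en-1-yl]ethyl}-1,3,2-dioxaborolane | CC1(C)OB(OC1(C)C)[C@H](C)[C@H]2CCC(C)=CC2
F2 | step 6 | (1R)-1-[(1S)-4-methylcyclohex-3-en-1-yl]ethan-1-ol | O[C@H](C)[C@H]1CCC(C)=CC1
F3 | step 6 | (1R)-1-[(1S)-4-methylcyclohex-3-en-1-yl]ethyl 2,4,6-tri(propan-2-yl)benzoate | CC(C)c1cc(C(C)C)c(C(=O)O[C@H](C)[C@H]2CCC(C)=CC2)c(C(C)C)c1
F4 | step 6 | 4,4,5,5-tetramethyl-2-(4-methylpent-3-en-1-yl)-1,3,2-dioxaborolane | CC(C)=CCCB1OC(C)(C)C(C)(C)O1
F5 | step 7 | bromo[(3R,6S)-2,2,6-trimethyl-6-[(1S)-4-methylcyclohex-3-en-1-yl]oxan-3-yl]mercury | CC1(C)O[C@](C)([C@H]2CCC(C)=CC2)CC[C@H]1[Hg]Br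
F6 | step 7 | (6S)-2,2,6-trimethyl-6-[(1S)-4-methylcyclohex-3-en-1-yl]oxan-3-ol (C3 epimers) | CC1(C)O[C@](C)([C@H]2CCC(C)=CC2)CCC1O
F7 | step 7 | (6S)-2,2,6-trimethyl-6-[(1S)-4-methylcyclohex-3-en-1-yl]oxan-3-one | CC1(C)O[C@](C)([C@H]2CCC(C)=CC2)CCC1=O
F8 | step 7 | (3S,6S)-2,2,6-trimethyl-6-[(1S)-4-methylcyclohex-3-en-1-yl]oxan-3-ol | CC1(C)O[C@](C)([C@H]2CCC(C)=CC2)CC[C@@H]1O
F9 | step 7 | (3S,6S)-2,2,6-trimethyl-6-[(1S)-4-methylcyclohex-3-en-1-yl]oxan-3-yl chloromethanesulfonate | CC1(C)O[C@](C)([C@H]2CCC(C)=CC2)CC[C@@H]1OS(=O)(=O)CCl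
F10 | step 9 | (3R,6S)-3-bromo-6-[(1S,5R)-5-chloro-4-methylcyclohex-3-en-1-yl]-2,2,6-trimethyloxane | CC1(C)O[C@](C)([C@H]2CC=C(C)[C@H](Cl)C2)CC[C@H]1Br
F11 | step 9 | (3R,6S)-3-bromo-6-[(1S,3R)-3-chloro-4-methylidenecyclohexyl]-2,2,6-trimethyloxane | CC1(C)O[C@](C)([C@H]2CCC(=C)[C@H](Cl)C2)CC[C@H]1Br
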